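The target is the product asked for. Its share y (a selectivity) is target over everything made from the starting material, and Friday's, Saturday's and Monday's differ in temperature.

| setting | south-west | south | north | Friday's | Saturday's | Monday's |
|---|---|---|---|---|---|---|
| starting material | 0.15 M | 0.60 M | 0.30 M | 0.30 M | 0.30 M | 0.30 M |
| first nucleophile | 2 equiv | 2 equiv | 2 equiv | 2.00 equiv | 2.00 equiv | 2.00 equiv |
| second nucleophile | 4 equiv | 4 equiv | 8 equiv | 4.00 equiv | 4.00 equiv | 4.00 equiv |
| temperature | 15 °C | 35 °C | 15 °C | 35 °C | 20 °C | 50 °C |
| remark | run made earlier | run made earlier | run made earlier |  |  |  |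
| time |  |  |  | 5.0 h | 5.0 h | 5.0 h |

| run | time / h | target / % | other capture product / % | solvolysis product / % |
|---|---|---|---|---|
| south-west | 0.500 | 0 | 0 | 0 |
| south-west | 2.00 | 0.6 | 0 | 0 |
| south-west | 2.50 | 1.5 | 0.5 | 0.1 |
| south-west | 4.00 | 0 | 0.1 | 0 |
| south-west | 6.00 | 0 | 0.3 | 0.5 |
| south-west | 8.00 | 0 | 1.0 | 0.8 |
| south-west | 10.0 | 0.8 | 1.8 | 1.7 |
| south | 0.200 | 0 | 0 | 1.7 |
| south | 0.667 | 0 | 1.1 | 0 |
| south | 1.00 | 0.2 | 0.2 | 1.6 |
| south | 1.50 | 0.8 | 4.4 | 0 |
| south | 2.50 | 0.6 | 3.5 | 0.5 |
| south | 3.00 | 0 | 6.3 | 1.9 |
| south | 4.00 | 1.9 | 10.0 | 1.9 |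
| north | 2.50 | 0 | 1.1 | 0.5 |
| north | 4.00 | 0 | 0 | 1.3 |
| north | 6.00 | 0 | 0.4 | 1.3 |
| north | 8.00 | 0 | 0.6 | 0 |
| north | 10.0 | 0 | 1.6 | 0 |

(scatter of a reading: 1 percentage point)

* which flask leads in share of target in all that became target or other capture product or solvolysis product or over-reaction product ("all alike" within 1.5 percentage points) (Friday's / Saturday's / Monday's / all alike)
* share of target in all that became target or other capture product or solvolysis product or over-reaction product, Friday's
* share of target in all that became target or other capture product or solvolysis product or over-reaction product, Saturday's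
* share of target in all that became target or other capture product or solvolysis product or over-reaction product, Monday's



A bench rule says that parallel products keep their ratio, so one reading of y holds at any conversion. The last south reading gives y = 13.8%, with over-reaction product unread. The rule's border appears when the last four south readings are summed in pairs. Target goes from 1.40% to 1.90%, but all read products go from 9.80% to 22.0%. The growth ratios are 1.36 and 2.24. Each target sum carries a scatter of 1.4 percentage points, so this lag is a suspicion.

My reckoning takes it seriously. The mean target of those four readings is 0.825%. Call it the standing stock S, the target level that holds while other products pile up. Then y = S/M, with M the total made. Assuming that percent made per hour ignores concentration, the south run gives M = 17.2% for Friday's, so y = 4.78%. The south and south-west rates differ by a factor 8.02. Scaled with temperature, this gives Monday's M = 82.2%, so y = 1.00%. Saturday's M = 3.62% lies below the 4.90% that the early south pair read on average, so I keep that pair's y = 14.3%. Saturday's then leads.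

The forecast says 13%, 17% and 9% in the order asked, with Saturday's leading: “Cooler probably favours target slightly, while heat likely adds over-reaction and loses target.” It names the same leader as my reckoning but sets Friday's and Monday's higher.

    starting material → intermediate (k = 0.166 h⁻¹, Ea = 97.0 kJ mol⁻¹)
    first nucleophile + intermediate ⇌ target (K = 25.1 M⁻¹, k = 318 M⁻¹ h⁻¹, Ea = 56.0 kJ mol⁻¹, ΔH = −58.0 kJ mol⁻¹)
    second nucleophile + intermediate → other capture product (k = 336 M⁻¹ h⁻¹, Ea = 41.0 kJ mol⁻¹)
    intermediate → solvolysis product (k = 484 h⁻¹, Ea = 95.0 kJ mol⁻¹)
    second nucleophile + target → over-reaction product (k = 0.0712 M⁻¹ h⁻¹, Ea = 85.0 kJ mol⁻¹)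
    (constants at 50 °C)

The flasks give 2.93%, 13.6% and 0.226%, and Saturday's leads. In Friday's, starting material kept passing on, with 86.7% present at 5.00 h, while other capture product rose from 4.46% at 2.50 h to 8.86% at 5.00 h. Target stood at 0.400% at 2.50 h and 0.391% at 5.00 h, its exchange with intermediate relaxing in 0.589 min, shorter than the run. S over Friday's turnover at 5.00 h gives 6.19%, which is 2.11 times its share. Friday's read at 80 min has share 9.41%, and S over its turnover gives 22.1%, 2.35 times that.

Readings and results stem from a simulated flask from invented constants, and the scatter is random.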